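Read at 40 h, alpha should have stopped, so your hunch that it ends higher can be tested on the stopping points.

| setting | teal | ochre | violet | beta | alpha |
|---|---|---|---|---|---|
| free monomer | 0.014 M | 0.051 M | 0.020 M | 0.060 M | 0.020 M |
| initiator | 0.50 mM | 0.50 mM | 0.44 mM | 0.25 mM | 0.50 mM |
| temperature | 25 °C | 50 °C | 25 °C | 30 °C | 70 °C |
| remark | run made earlier | run made earlier | run made earlier |  |  |
| time |  |  |  | 40 h | 40 h |

| run | time / h | monomer in chains / % | free monomer / % |
|---|---|---|---|
| teal | 15.0 | 0 | 100.2 |
| teal | 40.0 | 2.5 | 97.8 |
| teal | 72.0 | 8.6 | 92.6 |
| teal | 120 | 15.8 | 86.7 |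
| teal | 144 | 18.6 | 83.1 |
| teal | 192 | 24.8 | 74.1 |
| teal | 288 | 37.7 | 61.8 |
| ochre | 6.00 | 9.3 | 91.0 |
| ochre | 8.00 | 14.3 | 87.5 |
| ochre | 15.0 | 22.0 | 77.3 |
| ochre | 20.0 | 26.3 | 73.2 |
| ochre | 30.0 | 27.8 | 69.7 |
| ochre | 60.0 | 30.4 | 69.4 |
| ochre | 72.0 | 30.0 | 70.1 |
| violet | 25.0 | 1.2 | 100.0 |
| violet | 40.0 | 0 | 98.3 |
| violet | 72.0 | 8.0 | 93.4 |
| violet | 144 | 19.7 | 80.1 |
| violet | 288 | 34.0 | 62.4 |

(each reading ± 1 percentage point)

* which one finishes higher in amount of monomer in chains, in percent of the free monomer charged ("neither" within 2 percentage points) (beta / alpha / neither)
* amount of monomer in chains at the end, in percent of the free monomer charged, beta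
* amount of monomer in chains at the end, in percent of the free monomer charged, alpha

- steps under discussion: living end + monomer in chains -> dead end; free monomer + initiator -> living end + monomer in chains; free monomer + living end -> monomer in chains + living end

Work with the fraction f of free monomer left, not the fraction made. A living end either adds free monomer, at a rate proportional to [free monomer], or dies on monomer in chains, at a rate proportional to [monomer in chains], so time drops out of the contest between them. If the charged initiator ends up as dead ends, integrating gives [initiator]/[free monomer], both at charge, equal to the stopping ratio times the bracket ln(1/f) − 1 + f. The stopping ratio is the termination constant over the propagation constant. Ochre's free monomer readings stay level within their scatter from 30.0 h, and the last reading of 70.1 % makes the bracket 0.0562, so the stopping ratio reads 0.174, with the scatter of that reading in it.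

I assume that ratio holds at the other temperatures. Ochre, at 50 °C against alpha's 70 °C, read level at 30.0 h, earlier than 40 h, so I take alpha as stopped by then. The bracket inverts closely: with s the square root of 2 times the bracket, the fraction lost is s minus s squared over 3. Each dead end also removes one unit from the chains, so I subtract the charge ratio. Alpha then loses 44.0 % and stops at 41.5 % in chains. Beta's stopping point is 19.9 %, lower than alpha's. That is the ceiling of dead-end polymerization. Teal, at 25 °C against beta's 30 °C, read 2.5 % at 40.0 h, less than beta's stopping point, so I expect beta to lie under that point at 40 h and leave its number to the forecast.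

The forecast names alpha, with 42 % for alpha and 6.5 % for beta, and says of alpha that “the plateau sets the result”. My alpha figure differs slightly from its figure.

The flasks give 45.5 % for alpha and 6.60 % for beta, so alpha finishes higher.

    living end + monomer in chains → dead end (k = 35.0 /M/h, Ea = 58.0 kJ/mol)
    free monomer + initiator → living end + monomer in chains (k = 21.0 /M/h, Ea = 76.0 kJ/mol)
    free monomer + living end → monomer in chains + living end, rate k3*[living end]*[free monomer] (k = 230 /M/h, Ea = 60.0 kJ/mol)
    (constants at 70 °C)

Alpha kept 52 % of its free monomer at 40.0 h, against 56.0 % reckoned from the stopping ratio of 0.174. A neighbour flask is charged with 1.3 × 10⁻⁴ M of initiator, all else as in alpha. The same reckoning loses 24.8 % of the free monomer and puts 24.2 % in chains. At 40.0 h that flask holds 0 % of its initiator and 26.0 % of monomer in chains.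

All runs are simulated on assumed constants.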